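The earlier runs and the new flask are calculated from invented constants, and the scatter is random.

The pitfall in a curve that stalls at a few per cent is to read the plateau as a fixed amount of product, as if each free catalyst held a set number of turnovers. That is my first extreme version.

| flask | left-handed substrate | right-handed substrate | partner | free catalyst | remark | time |
|---|---|---|---|---|---|---|
| dusk | 0.50 mM | 0.50 mM | 2.2 mM | 2 µM | run made earlier |  |
| winter | 2 mM | 2 mM | 2.2 mM | 2 µM | run made earlier |  |
| summer | 1 mM | 1 mM | 2.2 mM | 4 µM | run made earlier |  |
| flask | 1.0 mM | 1.0 mM | 2.20 mM | 2.0 µM |  | 6.0 min |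

| run | time / min | left-handed substrate / % | right-handed substrate / % |
|---|---|---|---|
| dusk | 0.333 | 48.9 | 48.7 |
| dusk | 1.00 | 47.5 | 47.6 |
| dusk | 1.50 | 47.5 | 47.3 |
| dusk | 2.50 | 46.8 | 46.6 |
| dusk | 4.00 | 46.5 | 46.8 |
| dusk | 5.00 | 46.5 | 46.1 |
| winter | 0.417 | 48.1 | 48.3 |
| winter | 0.667 | 47.9 | 48.3 |
| winter | 1.00 | 47.9 | 47.8 |
| winter | 2.00 | 47.1 | 47.2 |
| winter | 3.00 | 47.2 | 47.0 |
| winter | 5.00 | 46.9 | 47.1 |
| summer | 0.417 | 47.7 | 47.9 |
| summer | 0.667 | 47.1 | 48.0 |
| summer | 1.33 | 46.2 | 46.9 |
| summer | 2.50 | 45.3 | 46.0 |
| summer | 5.00 | 45.6 | 45.2 |

(standard deviation of a reading: 0.3 percentage points)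

- free catalyst is single-handed; left-handed substrate and right-handed substrate are mirror images of each other, charged as a racemate, each of them at the stated concentration
- an excess is the difference of the two amounts in percent of their sum
- an excess is below zero if the other one leads

At its last reading the dusk run has made 0.0740 mM of product and the winter run 0.240 mM, both on 2 µM of free catalyst. Carried to the flask, these amounts give 3.70% and 12.0% reacted, which cannot both hold.

The second extreme is a free catalyst with a fixed life whatever the substrate charge, and a loss pseudo-first-order in substrate, so that each charge loses the same fraction. The natural log of substrate charged over substrate left on the plateau should then come out alike. It is 0.0769 in the dusk run and 0.0619 in the winter run, with mean 0.0694, and this mean is what I carry: the dose of one catalyst life. The dusk and winter runs lie between the two versions and closer to this one, since the winter product over the dusk product reads 3.24, nearer the charge ratio 4.00 than 1. I set the summer run aside: it differs in its 4 µM of free catalyst, and its dose reads 0.0965, above the mean. The flask has 2.0 µM of free catalyst and a substrate charge between dusk and winter, so I reckon 6.70% reacted.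

* part of the left-handed substrate and right-handed substrate charged together that has reacted at 6.0 min
* excess of left-handed product over right-handed product in the product at 6.0 min
* excess of right-handed substrate over left-handed substrate among what is left of the two at 6.0 min

The forecast gives c 7% (5.6% to 8.5%), higher than my figure, eP 2% (−0.5% to 4.5%) and eS 0.15% (−0.04% to 0.36%), noting: “Selectivity is barely visible”.

The flask gives c 6.71%, eP 52.2% and eS 0.00544%.

    2 free catalyst → spent catalyst (k = 1.00 × 10⁶ M⁻¹ s⁻¹)
    2 free catalyst ⇌ resting dimer, settled at all times (K = 1.90 × 10⁷ M⁻¹)
    partner + free catalyst + left-handed substrate → free catalyst + left-handed product (k = 4.80 × 10⁶ M⁻² s⁻¹)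
    left-handed substrate ⇌ right-handed substrate (k = 0.0830 s⁻¹)
    partner + free catalyst + right-handed substrate → free catalyst + right-handed product (k = 1.50 × 10⁶ M⁻² s⁻¹)

At 6.00 min the flask holds 5.11% of left-handed product against 1.60% of right-handed product, with left-handed substrate at 46.6% and right-handed substrate at 46.6%. Partner enters both product steps at first order, so for c(partner) at 8.8 mM, all else as in this flask, I multiply the dose by 4.00 to 0.278, which reckons 24.2% reacted. That neighbour flask stands at 24.2% reacted.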